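**Remark on the chemistry.** The side chain is numbered from the benzylic carbon C1' to C16'. The nerol unit supplies C9'–C16' together with both the 11'- and the 15'-methyl group, ten carbons in all. The two coupling partners and the coupling product were checked against the target, atom by atom and centre by centre, and needed no correction. The one refinement is in the reagents of the key step: slightly more than two equivalents of a sodium amide base in THF/DMPU, because the hydroxyl group consumes one equivalent and the epoxide migration needs a loosely paired alkoxide.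

## Structural features

The target is a 1,4-benzoquinone with a methyl group at C2 and, at C6, an acyclic C16 chain with four methyl branches, attached through the benzylic and allylic carbon C1'. The chain holds three trisubstituted double bonds: C2'=C3' and C6'=C7', both E, and the terminal isopropylidene C14'=C15'. The only stereocentres are the neighbouring C10' (secondary carbinol) and C11' (tertiary, methyl-bearing carbinol), both S; they form a vicinal diol whose C–O bonds are syn when C9'–C12' is drawn extended. The quinone is the fragile group, since it tolerates neither carbanions nor hydride nor strong base; the vicinal diol can be cleaved by strong oxidants, and the tertiary alcohol between two olefins invites acid-induced cyclisation. The real difficulty is to place this diol, in one relative and absolute configuration, inside a chain whose trisubstituted olefins an oxidant can hardly tell apart, while both E geometries are kept. The key step exploits two facts. First, C9'–C16' with the methyl groups on C11' and C15' is the skeleton of nerol, whose 2,3-epoxide already carries the C11' oxygen and delivers the C10' oxygen after migration to C9'/C10' with one inversion at C10'. Second, C8' is allylic to C6'=C7' and can therefore carry a sulfone and react as a carbanion.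

## Logic of the disconnections

17 ⇒ 16. The two ring carbonyl groups are traced back to aryl methyl ethers (two O–CH3 bonds). The ring has to travel as an arene because a quinone would not survive carbanions, hydride or palladium hydride. The gain is an inert ring through all C–C bond formation. The demand is a final oxidant that attacks the electron-rich ring faster than the diol or the olefins.

16 ⇒ 15. A sulfonyl group is placed on C8' (C8'–H becomes C8'–S). It makes the allylic C8' a carbanion site and so opens the chain to a cut next to it. The price is one reductive step. That step must leave C6'=C7' in place and E, and must tolerate two free hydroxyls.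

15 ⇒ 11 + 13 (through 14). The C8'–C9' bond is cut. This splits the chain near its middle into two pieces of monoterpene size and puts both stereocentres into 13, one catalytic step from 12. The forward step must first move the oxirane of 13 from C10'/C11' to C9'/C10' (14), then alkylate at C9' only and at the α-carbon of the sulfone anion only.

13 ⇒ 12. Both C–O bonds of the oxirane are cut. The allylic hydroxyl directs a catalytic asymmetric epoxidation, so an achiral, purchasable alcohol remains. The forward step needs reagent control of the olefin face on a Z-allylic alcohol and no reaction at the remote olefin.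

11 ⇒ 8 + 9 (through 10). The C8'–S bond is cut. Sulfur is introduced as a nucleophile on an activated primary allylic carbon. The substitution must proceed without allylic transposition and through sulfur, not oxygen, of the ambident anion.

8 ⇒ 6 (through 7). The C8'–O bond is cut, which makes the forward step a C–H oxidation. The gain is a precursor with no chain functionality other than olefins. The oxidation must pick the E-methyl of the terminal olefin out of three allylic methyl groups and several allylic methylenes.

6 ⇒ 3 + 4 (through 5). The aryl–C1' bond is cut. Ring and C10 chain become two simple pieces, one of them purchased. The forward step needs attack at the primary (α) carbon of the allylic electrophile with the 2'E geometry kept.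

3 ⇒ 2 ⇒ 1. One O–CH3 bond and the C–Br bond are cut. The substitution pattern of the ring is then already present in a purchasable phenol. Bromination must go to the single free position ortho to the hydroxyl without oxidising the ring.

## Other disconnections considered

Alternative 1: The cut runs through three ring bonds (C4–C5, C6–C1 and C1–C2 in quinone numbering), so the ring is made last. In the forward sense the alkenyl(methoxy)carbene chromium complex A1 and the terminal alkyne A2, which carries the whole side chain with the diol as an acetonide, would combine with one CO ligand in a Dötz benzannulation to the 4-methoxyphenol A3.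
- In favour: the usual regiochemistry (alkyne substituent next to the new hydroxyl) gives exactly the 2-methyl-6-alkyl pattern, and no aryl halide chemistry is needed. A3 is a 4-methoxyphenol, which should be oxidised to the quinone under milder conditions than a dimethyl ether; on this point the alternative is the better plan.
- Against: the key step solves none of the hard problems. The diol and both E-olefins must already be in A2 and would most simply come from the same epoxynerol chemistry. A2 ends in a skipped enyne whose doubly activated CH2 isomerises easily. A stoichiometric zerovalent chromium carbonyl reagent is needed, and an acetonide must be put on and taken off.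
- Comparison: in structure, the chosen plan spends its key step on the chain and the diol and buys the arene, whereas this plan spends it on the arene. In mechanism, the benzannulation is an established reaction class and is the better of the two on precedent. In step economy it should be clearly longer.

Alternative 2: The cut is the sp3–sp2 bond C5'–C6'. The redox-active ester A4 would lose CO2 at a nickel catalyst under constant-current reduction and couple with the E vinyl iodide A5 to give the fully protected target A6.
- In favour: the C6'=C7' geometry is fixed in A5 before the coupling. No activating group has to be removed afterwards, which is better than the sulfone of the chosen plan. This reaction class has been applied to polyene chains, so its precedent is closer than that of the chosen key step.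
- Against: the stereochemical problem is only moved, because A5 must already contain the protected diol. A4 needs its own construction of the C2'=C3' olefin. The primary C5' radical is homoallylic, and reduction or dimerisation can compete with capture by nickel. An electrolysis set-up and acetonide protection and removal add effort.
- Comparison: in structure, both plans cut the chain in its middle, but here both halves need several steps and the diol half is the harder one. In mechanism, the alternative is the equal or the better on precedent and on mildness. In step economy the chosen plan should be shorter, since its two partners are five steps and one step from purchased materials.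

Alternative 3: The cut is the C10'–C11' bond between the two carbinol carbons. The aldehyde A7 would react with the Z γ,γ-disubstituted boronate A8 through its oxygenated γ-carbon under a chiral phosphoric acid, by a closed six-membered transition state, to give A9 with both stereocentres and a vinyl group.
- In favour: one catalytic step forms a C–C bond and both stereocentres, and the other diastereomer would be reachable from the E boronate. That flexibility is a point on which it is better than the chosen plan, which is tied to the geometry of nerol.
- Against: A8 is a tetrasubstituted enol-ether boronate that must be geometrically pure, since any E isomer erodes the diastereomer ratio directly. γ,γ-Disubstituted reagents add slowly, and enantiocontrol with a linear aliphatic aldehyde is uncertain. After the key step, three carbons must still be added at the vinyl group by hydroboration and cross-coupling, and a tertiary MOM ether must be cleaved by acid next to olefins. A7 itself needs a two-carbon homologation beyond C8'.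
- Comparison: in structure, the chosen plan imports C9'–C16' in one piece and this plan assembles it in three. In mechanism, both rely on catalyst-controlled asymmetric steps, and the alternative is the equal of the chosen plan in that its stereocontrol is catalytic. In step economy the alternative should be longer by several steps.

Key step: step 7

## Route

Step 1
Reactants: 1 4-methoxy-2-methylphenol
Product: 2 2-bromo-4-methoxy-6-methylphenol
Conditions: NBS (1.0 equiv), CH2Cl2, 0 °C, dark
Reagents that add atoms: N-bromosuccinimide, O=C1CCC(=O)N1Br
Why: Electrophilic aromatic bromination; the free hydroxyl directs to its only open ortho position, because the para position carries OMe and the other ortho position the methyl group. One equivalent of NBS in an aprotic solvent at 0 °C should avoid oxidation of the 4-methoxyphenol to a quinone.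

Step 2
Reactants: 2 2-bromo-4-methoxy-6-methylphenol
Product: 3 1-bromo-2,5-dimethoxy-3-methylbenzene
Conditions: MeI, K2CO3, DMF, rt
Reagents that add atoms: iodomethane, CI
Why: Williamson ether synthesis (SN2 of the phenoxide on MeI); the two ortho substituents slow the reaction but should not block it in DMF.

Step 3
Reactants: 3 1-bromo-2,5-dimethoxy-3-methylbenzene; 4 geranyl bromide [(2E)-1-bromo-3,7-dimethylocta-2,6-diene]
Product: 6 1-[(2E)-3,7-dimethylocta-2,6-dien-1-yl]-2,5-dimethoxy-3-methylbenzene, via arylmagnesium bromide 5 (not isolated)
Conditions: Mg, I2 (cat.), THF, 45 °C; then CuI (5 mol%), 4, THF, −20 °C → rt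
Reagents that add atoms: magnesium, [Mg] (held only in intermediate 5)
Why: Grignard formation followed by copper-catalysed allylic substitution at the primary carbon of 4. Attack at the γ-carbon would create a quaternary centre and is disfavoured, so the E-olefin should be carried over unchanged.

Step 4
Reactants: 6 1-[(2E)-3,7-dimethylocta-2,6-dien-1-yl]-2,5-dimethoxy-3-methylbenzene
Product: 8 (2E,6E)-8-(2,5-dimethoxy-3-methylphenyl)-2,6-dimethylocta-2,6-dien-1-ol, via E-enal 7 (not isolated)
Conditions: SeO2 (0.3 equiv), t-BuOOH (3 equiv), salicylic acid (0.1 equiv), CH2Cl2, 0 °C → rt; then NaBH4, MeOH, 0 °C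
Reagents that add atoms: selenium dioxide, O=[Se]=O (oxygen carrier); tert-butyl hydroperoxide, CC(C)(C)OO (terminal oxygen source)
Why: Riley allylic oxidation in its catalytic SeO2/t-BuOOH form; an ene reaction at the terminal, least hindered trisubstituted olefin and a [2,3]-sigmatropic shift place oxygen on the E-methyl group. The part of the material that is over-oxidised to enal 7 is returned to 8 by NaBH4.

Step 5
Reactants: 8 (2E,6E)-8-(2,5-dimethoxy-3-methylphenyl)-2,6-dimethylocta-2,6-dien-1-ol; 9 sodium benzenesulfinate
Product: 11 1-[(2E,6E)-8-(benzenesulfonyl)-3,7-dimethylocta-2,6-dien-1-yl]-2,5-dimethoxy-3-methylbenzene, via allylic bromide 10 (not isolated)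
Conditions: PBr3 (0.4 equiv), Et2O, −10 °C; then 9 (1.5 equiv), DMF, rt
Reagents that add atoms: sodium benzenesulfinate (compound 9), [Na+].[O-]S(=O)c1ccccc1; phosphorus tribromide, BrP(Br)Br (its bromine stays only in intermediate 10)
Why: Conversion of the primary allylic alcohol to the bromide, then SN2 displacement by the soft sulfur atom of the sulfinate in a dipolar solvent, which should give the sulfone and not the sulfinate ester. Both substitutions occur at the primary carbon, so the E geometry should be kept.

Step 6
Reactants: 12 nerol [(2Z)-3,7-dimethylocta-2,6-dien-1-ol]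
Product: 13 (2R,3S)-2,3-epoxynerol {[(2R,3S)-3-methyl-3-(4-methylpent-3-en-1-yl)oxiran-2-yl]methanol}
Conditions: Ti(OiPr)4 (5 mol%), D-(−)-diethyl tartrate (7 mol%), t-BuOOH (anhydrous, 2 equiv), 4 Å molecular sieves, CH2Cl2, −20 °C
Reagents that add atoms: tert-butyl hydroperoxide, CC(C)(C)OO
Why: Katsuki–Sharpless asymmetric epoxidation; the titanium tartrate binds the allylic hydroxyl, so only C2=C3 should react and the remote olefin stays. The D-(−)-tartrate delivers oxygen syn to the face that gives 2R,3S, which fixes C11' in its final configuration and C10' in the configuration that one later inversion turns into S. The enantiomeric purity of the target rests on this step.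

Step 7
Reactants: 11 1-[(2E,6E)-8-(benzenesulfonyl)-3,7-dimethylocta-2,6-dien-1-yl]-2,5-dimethoxy-3-methylbenzene; 13 (2R,3S)-2,3-epoxynerol
Product: 15 (6S,7S,10E,14E)-9-(benzenesulfonyl)-16-(2,5-dimethoxy-3-methylphenyl)-2,6,10,14-tetramethylhexadeca-2,10,14-triene-6,7-diol as both epimers at the sulfone carbon C8', via terminal epoxide alkoxide 14 (not isolated)
Conditions: 11 (1.2 equiv), NaN(SiMe3)2 (1.25 equiv), THF, −78 °C; then sodium alkoxide of 13 (13, NaN(SiMe3)2 1.0 equiv, THF, −78 → 0 °C) and DMPU (THF/DMPU 5:1), −78 °C → rt, 40 °C if needed; aq. NH4Cl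
Reagents that add atoms: none
Why: Proposed new method: with both partners deprotonated, the sodium alkoxide of 13 should equilibrate by Payne rearrangement (intramolecular SN2 attack of the C9' oxygen on C10', with inversion) with the terminal epoxide 14, and the sulfone-stabilised allyl anion of 11 should open 14 at its unhindered CH2 by intermolecular SN2, so that the minor but far more reactive isomer is drained and the C8'–C9' bond forms. The closest known reaction types are the Payne rearrangement with capture of the terminal epoxide in the same flask by thiolates, amines, cyanide or sulfonium ylides, and the opening of terminal epoxides by metalated allylic sulfones; the new element is their combination, with a carbanion, in an aprotic medium. No ring is closed; the oxirane of 14 is opened and ends as the C10' hydroxyl. C10' is set by substrate control: it has the configuration of C2 of 13 after exactly one inversion (S), while C11' keeps the oxygen and the configuration from the epoxidation (S). C8' forms without control as both epimers, which does not matter because that centre becomes CH2 in step 8. The step needs attack at C9' and not at the oxirane carbons of 13; the fully substituted C11' and the alkoxide-flanked C10' of 13, set against the open CH2 of 14, should secure this. It also needs α- and not γ-alkylation of the allyl sulfone anion, which charge localisation next to sulfur should secure and which also preserves the C6'=C7' geometry. Sodium and DMPU are chosen because lithium alkoxides undergo the epoxide shift sluggishly in ethers, and the C1' protons are about ten pKa units less acidic than C8'–H, so no second anion should form.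

Step 8
Reactants: 15 (6S,7S,10E,14E)-9-(benzenesulfonyl)-16-(2,5-dimethoxy-3-methylphenyl)-2,6,10,14-tetramethylhexadeca-2,10,14-triene-6,7-diol
Product: 16 (6S,7S,10E,14E)-16-(2,5-dimethoxy-3-methylphenyl)-2,6,10,14-tetramethylhexadeca-2,10,14-triene-6,7-diol
Conditions: LiBHEt3 (5 equiv), PdCl2(dppp) (5 mol%), THF, 0 °C → rt; aq. NH4Cl
Reagents that add atoms: none
Why: Palladium-catalysed reductive desulfonylation of an allylic sulfone; zerovalent palladium formed from PdCl2(dppp) by hydride ionises the C–S bond to a π-allyl complex, and hydride is returned to the carbon that carried sulfur, which in prenyl-type sulfones keeps the double bond in place and E. The excess hydride first converts both hydroxyls to alkoxyborates, and the C10' and C11' centres are not touched.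

Step 9
Reactants: 16 (6S,7S,10E,14E)-16-(2,5-dimethoxy-3-methylphenyl)-2,6,10,14-tetramethylhexadeca-2,10,14-triene-6,7-diol
Product: 17 2-[(2E,6E,10S,11S)-10,11-dihydroxy-3,7,11,15-tetramethylhexadeca-2,6,14-trien-1-yl]-6-methylcyclohexa-2,5-diene-1,4-dione
Conditions: (NH4)2Ce(NO3)6 (2.5 equiv), MeCN/H2O (2:1), 0 °C, short reaction time
Reagents that add atoms: water, O
Why: Oxidative demethylation of a hydroquinone dimethyl ether by (NH4)2Ce(NO3)6; two one-electron oxidations of the arene, addition of water at the two methoxy-bearing ring carbons and loss of methanol should give the para-quinone. The electron-rich ring should be oxidised much faster than the isolated olefins or the diol at 0 °C.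

## Compound list

1 | 4-methoxy-2-methylphenol | Cc1cc(OC)ccc1O | starting material
2 | 2-bromo-4-methoxy-6-methylphenol | Cc1cc(OC)cc(Br)c1O | intermediate
3 | 1-bromo-2,5-dimethoxy-3-methylbenzene | Cc1cc(OC)cc(Br)c1OC | intermediate
4 | geranyl bromide, (2E)-1-bromo-3,7-dimethylocta-2,6-diene | CC(C)=CCC/C(C)=C/CBr | starting material
5 | (2,5-dimethoxy-3-methylphenyl)magnesium bromide | Cc1cc(OC)cc([Mg]Br)c1OC | intermediate (not isolated)
6 | 1-[(2E)-3,7-dimethylocta-2,6-dien-1-yl]-2,5-dimethoxy-3-methylbenzene | CC(C)=CCC/C(C)=C/Cc1cc(OC)cc(C)c1OC | intermediate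
7 | (2E,6E)-8-(2,5-dimethoxy-3-methylphenyl)-2,6-dimethylocta-2,6-dienal | O=C/C(C)=C/CC/C(C)=C/Cc1cc(OC)cc(C)c1OC | intermediate (not isolated)
8 | (2E,6E)-8-(2,5-dimethoxy-3-methylphenyl)-2,6-dimethylocta-2,6-dien-1-ol | OC/C(C)=C/CC/C(C)=C/Cc1cc(OC)cc(C)c1OC | intermediate
9 | sodium benzenesulfinate | [Na+].[O-]S(=O)c1ccccc1 | starting material
10 | 1-[(2E,6E)-8-bromo-3,7-dimethylocta-2,6-dien-1-yl]-2,5-dimethoxy-3-methylbenzene | BrC/C(C)=C/CC/C(C)=C/Cc1cc(OC)cc(C)c1OC | intermediate (not isolated)
11 | 1-[(2E,6E)-8-(benzenesulfonyl)-3,7-dimethylocta-2,6-dien-1-yl]-2,5-dimethoxy-3-methylbenzene | O=S(=O)(c1ccccc1)C/C(C)=C/CC/C(C)=C/Cc1cc(OC)cc(C)c1OC | intermediate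
12 | nerol, (2Z)-3,7-dimethylocta-2,6-dien-1-ol | CC(C)=CCC/C(C)=C\CO | starting material
13 | (2R,3S)-2,3-epoxynerol, [(2R,3S)-3-methyl-3-(4-methylpent-3-en-1-yl)oxiran-2-yl]methanol | CC(C)=CCC[C@]1(C)O[C@@H]1CO | intermediate
14 | sodium (2S)-6-methyl-2-[(2S)-oxiran-2-yl]hept-5-en-2-olate | CC(C)=CCC[C@](C)([O-])[C@@H]1CO1.[Na+] | intermediate (not isolated)
15 | (6S,7S,10E,14E)-9-(benzenesulfonyl)-16-(2,5-dimethoxy-3-methylphenyl)-2,6,10,14-tetramethylhexadeca-2,10,14-triene-6,7-diol, both epimers at the sulfone carbon | CC(C)=CCC[C@](C)(O)[C@@H](O)CC(S(=O)(=O)c1ccccc1)/C(C)=C/CC/C(C)=C/Cc1cc(OC)cc(C)c1OC | intermediate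
16 | (6S,7S,10E,14E)-16-(2,5-dimethoxy-3-methylphenyl)-2,6,10,14-tetramethylhexadeca-2,10,14-triene-6,7-diol | CC(C)=CCC[C@](C)(O)[C@@H](O)CC/C(C)=C/CC/C(C)=C/Cc1cc(OC)cc(C)c1OC | intermediate
17 | 2-[(2E,6E,10S,11S)-10,11-dihydroxy-3,7,11,15-tetramethylhexadeca-2,6,14-trien-1-yl]-6-methylcyclohexa-2,5-diene-1,4-dione | CC(C)=CCC[C@](C)(O)[C@@H](O)CC/C(C)=C/CC/C(C)=C/CC1=CC(=O)C=C(C)C1=O | target

## Step count and risk

Total step count: 9. Longest linear sequence: 8 steps (from 1 through steps 1–5 and 7–9); the second branch (12 to 13) is one step.

**Step 7 (key step).** Three things are most likely to go wrong.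
- The epoxide migration may be too slow in the ion-paired, aprotic medium. The trisubstituted oxirane of 13 would then remain as the only electrophile and could isomerise under base to an allylic alcohol.
- Charge repulsion between the carbanion and the alkoxide-bearing epoxide may slow the opening.
- A second alkylation at the still acidic C8' may occur.

Fallback by known chemistry, from 13 back to the route at 15, with the two events separated:
- 13 is heated with PhSH in aqueous NaOH/t-BuOH (Payne rearrangement with thiolate capture at C1) to give (2R,3S)-3,7-dimethyl-1-(phenylsulfanyl)oct-6-ene-2,3-diol F1. The descriptor at C2 changes only because sulfur raises the priority of C1.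
- S-methylation with Me3O+ BF4− in CH2Cl2 gives [(2R,3S)-2,3-dihydroxy-3,7-dimethyloct-6-en-1-yl](methyl)phenylsulfonium tetrafluoroborate F2 (not isolated).
- NaH at 0 °C closes F2 through the C2 oxygen to the isolable terminal epoxide (2S)-6-methyl-2-[(2S)-oxiran-2-yl]hept-5-en-2-ol F3; the mixture is worked up before the reverse shift can set in.
- The tertiary hydroxyl is capped with TESOTf/2,6-lutidine to give triethyl({(2S)-6-methyl-2-[(2S)-oxiran-2-yl]hept-5-en-2-yl}oxy)silane F4, so that no alkoxide remains to move the oxirane.
- Lithiated 11 (n-BuLi, THF, −78 °C) opens F4 at its CH2 with BF3·OEt2, the standard union of a sulfone anion with a terminal epoxide, to give the 11'-O-triethylsilyl ether of 15 F5.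
- TBAF returns 15.

**Step 4.** The oxidation may lose site selectivity, with an ene reaction also at the C2'=C3' olefin or at the Z-methyl group. It may also over-oxidise or stall, as is common for this oxidation on polyprenyl chains, and the loss would fall on an advanced intermediate.

Fallback, from 3 (as its Grignard reagent 5) back to the route at 8; the oxidation is moved to a cheap substrate in which the allylic acetate deactivates the nearer olefin:
- Geranyl acetate F6 (purchased) is oxidised with SeO2/t-BuOOH to (2E,6E)-8-hydroxy-3,7-dimethylocta-2,6-dien-1-yl acetate F7.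
- Silylation with TBSCl/imidazole gives (2E,6E)-8-[(tert-butyldimethylsilyl)oxy]-3,7-dimethylocta-2,6-dien-1-yl acetate F8.
- K2CO3/MeOH gives (2E,6E)-8-[(tert-butyldimethylsilyl)oxy]-3,7-dimethylocta-2,6-dien-1-ol F9.
- CBr4/PPh3 gives {[(2E,6E)-8-bromo-2,6-dimethylocta-2,6-dien-1-yl]oxy}(tert-butyl)dimethylsilane F10.
- Copper-catalysed coupling with 5, as in step 3, gives tert-butyl{[(2E,6E)-8-(2,5-dimethoxy-3-methylphenyl)-2,6-dimethylocta-2,6-dien-1-yl]oxy}dimethylsilane F11.
- TBAF gives 8.

**Step 8.** The π-allyl palladium intermediate may be captured by the C11' alkoxide, closing a five-membered cyclic ether, before hydride arrives. Hydride may also be delivered to C6', which would shift the double bond to C7'=C8'.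

Fallback, from 15 back to the route at 16, with the diol masked during the reduction:
- 2,2-Dimethoxypropane/PPTS converts 15 to the acetonide 1-{(2E,6E)-8-(benzenesulfonyl)-3,7-dimethyl-9-[(4S,5S)-2,2,5-trimethyl-5-(4-methylpent-3-en-1-yl)-1,3-dioxolan-4-yl]nona-2,6-dien-1-yl}-2,5-dimethoxy-3-methylbenzene F12.
- The same LiBHEt3/PdCl2(dppp) reduction, now without alkoxides, gives 1-{(2E,6E)-3,7-dimethyl-9-[(4S,5S)-2,2,5-trimethyl-5-(4-methylpent-3-en-1-yl)-1,3-dioxolan-4-yl]nona-2,6-dien-1-yl}-2,5-dimethoxy-3-methylbenzene F13, which has the same structure as A6.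
- Aqueous AcOH at 40 °C returns 16.

**Step 9.** Oxidative cleavage of the vicinal diol by tetravalent cerium may compete with oxidation of the arene, and the acidic medium may start cyclisation at the tertiary alcohol.

Fallback, from 16 back to the route at 17, with the diol masked during the oxidation:
- 16 is converted with 2,2-dimethoxypropane/PPTS to the acetonide 1-{(2E,6E)-3,7-dimethyl-9-[(4S,5S)-2,2,5-trimethyl-5-(4-methylpent-3-en-1-yl)-1,3-dioxolan-4-yl]nona-2,6-dien-1-yl}-2,5-dimethoxy-3-methylbenzene F13. If the fallback to step 8 was used, F13 is taken on directly.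
- (NH4)2Ce(NO3)6 in MeCN/H2O at 0 °C gives the quinone acetonide 2-{(2E,6E)-3,7-dimethyl-9-[(4S,5S)-2,2,5-trimethyl-5-(4-methylpent-3-en-1-yl)-1,3-dioxolan-4-yl]nona-2,6-dien-1-yl}-6-methylcyclohexa-2,5-diene-1,4-dione F14.
- Aqueous AcOH frees the diol to give 17; the quinone is stable to these conditions.

## Further compounds

F1 | step 7 | (2R,3S)-3,7-dimethyl-1-(phenylsulfanyl)oct-6-ene-2,3-diol | CC(C)=CCC[C@](C)(O)[C@@H](O)CSc1ccccc1
F2 | step 7 | [(2R,3S)-2,3-dihydroxy-3,7-dimethyloct-6-en-1-yl](methyl)phenylsulfonium tetrafluoroborate | CC(C)=CCC[C@](C)(O)[C@@H](O)C[S+](C)c1ccccc1.F[B-](F)(F)F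
F3 | step 7 | (2S)-6-methyl-2-[(2S)-oxiran-2-yl]hept-5-en-2-ol | CC(C)=CCC[C@](C)(O)[C@@H]1CO1
F4 | step 7 | triethyl({(2S)-6-methyl-2-[(2S)-oxiran-2-yl]hept-5-en-2-yl}oxy)silane | CC(C)=CCC[C@](C)(O[Si](CC)(CC)CC)[C@@H]1CO1
F5 | step 7 | 11'-O-triethylsilyl ether of 15, (6S,7S,10E,14E)-9-(benzenesulfonyl)-16-(2,5-dimethoxy-3-methylphenyl)-2,6,10,14-tetramethyl-6-[(triethylsilyl)oxy]hexadeca-2,10,14-trien-7-ol | CC(C)=CCC[C@](C)(O[Si](CC)(CC)CC)[C@@H](O)CC(S(=O)(=O)c1ccccc1)/C(C)=C/CC/C(C)=C/Cc1cc(OC)cc(C)c1OC
F6 | step 4 | geranyl acetate (purchased) | CC(C)=CCC/C(C)=C/COC(C)=O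
F7 | step 4 | (2E,6E)-8-hydroxy-3,7-dimethylocta-2,6-dien-1-yl acetate | CC(=O)OC/C=C(C)/CC/C=C(C)/CO
F8 | step 4 | (2E,6E)-8-[(tert-butyldimethylsilyl)oxy]-3,7-dimethylocta-2,6-dien-1-yl acetate | CC(=O)OC/C=C(C)/CC/C=C(C)/CO[Si](C)(C)C(C)(C)C
F9 | step 4 | (2E,6E)-8-[(tert-butyldimethylsilyl)oxy]-3,7-dimethylocta-2,6-dien-1-ol | OC/C=C(C)/CC/C=C(C)/CO[Si](C)(C)C(C)(C)C
F10 | step 4 | {[(2E,6E)-8-bromo-2,6-dimethylocta-2,6-dien-1-yl]oxy}(tert-butyl)dimethylsilane | BrC/C=C(C)/CC/C=C(C)/CO[Si](C)(C)C(C)(C)C
F11 | step 4 | tert-butyl{[(2E,6E)-8-(2,5-dimethoxy-3-methylphenyl)-2,6-dimethylocta-2,6-dien-1-yl]oxy}dimethylsilane | CC(C)(C)[Si](C)(C)OC/C(C)=C/CC/C(C)=C/Cc1cc(OC)cc(C)c1OC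
F12 | step 8 | 1-{(2E,6E)-8-(benzenesulfonyl)-3,7-dimethyl-9-[(4S,5S)-2,2,5-trimethyl-5-(4-methylpent-3-en-1-yl)-1,3-dioxolan-4-yl]nona-2,6-dien-1-yl}-2,5-dimethoxy-3-methylbenzene | CC(C)=CCC[C@]1(C)OC(C)(C)O[C@H]1CC(S(=O)(=O)c1ccccc1)/C(C)=C/CC/C(C)=C/Cc1cc(OC)cc(C)c1OC
F13 | step 8 | 1-{(2E,6E)-3,7-dimethyl-9-[(4S,5S)-2,2,5-trimethyl-5-(4-methylpent-3-en-1-yl)-1,3-dioxolan-4-yl]nona-2,6-dien-1-yl}-2,5-dimethoxy-3-methylbenzene | CC(C)=CCC[C@]1(C)OC(C)(C)O[C@H]1CC/C(C)=C/CC/C(C)=C/Cc1cc(OC)cc(C)c1OC
F14 | step 9 | 2-{(2E,6E)-3,7-dimethyl-9-[(4S,5S)-2,2,5-trimethyl-5-(4-methylpent-3-en-1-yl)-1,3-dioxolan-4-yl]nona-2,6-dien-1-yl}-6-methylcyclohexa-2,5-diene-1,4-dione | CC(C)=CCC[C@]1(C)OC(C)(C)O[C@H]1CC/C(C)=C/CC/C(C)=C/CC1=CC(=O)C=C(C)C1=O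
A1 | alternative 1 | pentacarbonyl[(2E)-1-methoxybut-2-en-1-ylidene]chromium | COC(/C=C/C)=[Cr](=C=O)(=C=O)(=C=O)(=C=O)=C=O
A2 | alternative 1 | (4S,5S)-5-[(3E,7E)-3,7-dimethylundeca-3,7-dien-10-yn-1-yl]-2,2,4-trimethyl-4-(4-methylpent-3-en-1-yl)-1,3-dioxolane | CC(C)=CCC[C@]1(C)OC(C)(C)O[C@H]1CC/C(C)=C/CC/C(C)=C/CC#C
A3 | alternative 1 | 2-{(2E,6E)-3,7-dimethyl-9-[(4S,5S)-2,2,5-trimethyl-5-(4-methylpent-3-en-1-yl)-1,3-dioxolan-4-yl]nona-2,6-dien-1-yl}-4-methoxy-6-methylphenol | CC(C)=CCC[C@]1(C)OC(C)(C)O[C@H]1CC/C(C)=C/CC/C(C)=C/Cc1cc(OC)cc(C)c1O
A4 | alternative 2 | 1,3-dioxoisoindolin-2-yl (4E)-6-(2,5-dimethoxy-3-methylphenyl)-4-methylhex-4-enoate | O=C(CC/C(C)=C/Cc1cc(OC)cc(C)c1OC)ON1C(=O)c2ccccc2C1=O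
A5 | alternative 2 | (4S,5S)-4-[(3E)-4-iodo-3-methylbut-3-en-1-yl]-2,2,5-trimethyl-5-(4-methylpent-3-en-1-yl)-1,3-dioxolane | CC(C)=CCC[C@]1(C)OC(C)(C)O[C@H]1CC/C(C)=C/I
A6 | alternative 2 | 1-{(2E,6E)-3,7-dimethyl-9-[(4S,5S)-2,2,5-trimethyl-5-(4-methylpent-3-en-1-yl)-1,3-dioxolan-4-yl]nona-2,6-dien-1-yl}-2,5-dimethoxy-3-methylbenzene | CC(C)=CCC[C@]1(C)OC(C)(C)O[C@H]1CC/C(C)=C/CC/C(C)=C/Cc1cc(OC)cc(C)c1OC
A7 | alternative 3 | (4E,8E)-10-(2,5-dimethoxy-3-methylphenyl)-4,8-dimethyldeca-4,8-dienal | O=CCC/C(C)=C/CC/C(C)=C/Cc1cc(OC)cc(C)c1OC
A8 | alternative 3 | 2-[(2Z)-3-(methoxymethoxy)but-2-en-1-yl]-4,4,5,5-tetramethyl-1,3,2-dioxaborolane | COCO/C(C)=C\CB1OC(C)(C)C(C)(C)O1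
A9 | alternative 3 | (3S,4S,7E,11E)-13-(2,5-dimethoxy-3-methylphenyl)-3-(methoxymethoxy)-3,7,11-trimethyltrideca-1,7,11-trien-4-ol | C=C[C@](C)(OCOC)[C@@H](O)CC/C(C)=C/CC/C(C)=C/Cc1cc(OC)cc(C)c1OC
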